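**Plan**

1. Retrosynthesis: the C6=CMe2 alkene goes back to a C6 ketone and the propanoic acid to a 3-hydroxypropyl chain; the arene–CH2 unit at C1 goes back to a C1 formyl group plus an aryllithium; C3–C4 goes back to C3=C4; then C4a–C8a and C1–C2 are cut together in a retro-[4+2] to an acyclic trienal.
2. Enabling feature: ring B (C1, C2, C3, C4, C4a, C8a) has its only two CH2 groups (C3, C4) adjacent and flanked by the four contiguous stereocentres C2, C1, C8a and C4a, and its quaternary C1 carries an exocyclic one-carbon arm. Ring B is therefore a hidden cyclohexene whose C8a=C1 dienophile is activated by a C1 formyl group, and ring A (C4a, C5, C6, C7, C8, C8a) is the four-atom tether C5–C8.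
3. Forward order: acyclic C5/C6 stereodiad by aldol, then the (E,E)-diene by alkyne carbometalation and alkenyl coupling, then the (E)-enal by Wittig reaction. One intramolecular Diels–Alder step then closes ring A through the shared C4a–C8a bond and completes ring B last through the C1–C2 bond; the arene is brought in afterwards as an intact unit.
4. End game: aryl addition, dissolving-metal deoxygenation and debenzylation, hydrogenation of C3=C4, oxidation to the C6 keto acid, isopropylidenation, unmasking of the hydroquinone.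
5. Stereochemistry: C5 and a temporary C6 benzyloxy group come from an Evans syn-aldol with the (R)-auxiliary. C1, C2, C4a and C8a come from the E geometries of enal and diene and an endo, chair-like transition state in which both tether substituents are equatorial.

Key step: step 12

Remark: locants of the bicyclic compounds follow decalin numbering (C1 quaternary arylmethyl carbon, C2 secondary methyl carbon, C4a and C8a ring fusion, C5 chain-bearing carbon, C6 isopropylidene carbon); β is the face of the C4a methyl group and α the opposite face.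

**Route**

Step 1
Reactants: 1 4-methoxy-2-methylphenol
Product: 2 2-bromo-4-methoxy-6-methylphenol
Conditions: NBS, MeCN, 0 °C → rt
Reagents that add atoms: N-bromosuccinimide, O=C1CCC(=O)N1Br
Why: Electrophilic aromatic bromination should go ortho to the free hydroxyl, because the para position carries OMe and the other ortho position the methyl group.

Step 2
Reactants: 2 2-bromo-4-methoxy-6-methylphenol
Product: 3 1-bromo-2,5-dimethoxy-3-methylbenzene
Conditions: MeI, K2CO3, acetone, reflux
Reagents that add atoms: iodomethane, CI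
Why: Williamson O-methylation of the phenoxide gives the hydroquinone dimethyl ether that serves as the masked hydroquinone.

Step 3
Reactants: 4 5-(benzyloxy)pentanoic acid; 5 (R)-4-benzyl-1,3-oxazolidin-2-one
Product: 6 (R)-4-benzyl-3-[5-(benzyloxy)pentanoyl]-1,3-oxazolidin-2-one
Conditions: DCC, DMAP (cat.), CH2Cl2, 0 °C → rt
Reagents that add atoms: none
Why: Carbodiimide activation with DMAP as acyl-transfer catalyst (Steglich-type N-acylation) should give the imide needed for auxiliary-controlled enolate chemistry.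

Step 4
Reactants: 6 (R)-4-benzyl-3-[5-(benzyloxy)pentanoyl]-1,3-oxazolidin-2-one; 7 4-[(tert-butyldimethylsilyl)oxy]butanal
Product: 9 (R)-4-benzyl-3-[(2R,3S)-2-[3-(benzyloxy)propyl]-6-[(tert-butyldimethylsilyl)oxy]-3-hydroxyhexanoyl]-1,3-oxazolidin-2-one, via dibutylboron (Z)-enolate 8 (not isolated)
Conditions: Bu2BOTf, iPr2NEt, CH2Cl2, −78 → 0 °C; then 7, −78 → 0 °C; pH 7 buffer, MeOH, H2O2
Reagents that add atoms: none
Why: In this Evans syn-aldol reaction the boron (Z)-enolate reacts through a closed Zimmerman–Traxler chair with the benzyl group of the (R)-auxiliary shielding one face, which should set the (2R,3S) syn stereodiad that becomes C5 and the temporary C6–O centre.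

Step 5
Reactants: 9 syn-aldol adduct
Product: 10 (R)-4-benzyl-3-[(2R,3S)-3-(benzyloxy)-2-[3-(benzyloxy)propyl]-6-[(tert-butyldimethylsilyl)oxy]hexanoyl]-1,3-oxazolidin-2-one
Conditions: benzyl 2,2,2-trichloroacetimidate, TfOH (cat.), CH2Cl2/cyclohexane, 0 °C
Reagents that add atoms: benzyl 2,2,2-trichloroacetimidate, N=C(OCc1ccccc1)C(Cl)(Cl)Cl
Why: Acid-catalysed O-benzylation with the trichloroacetimidate avoids base and therefore retro-aldol cleavage, and leaves both stereocentres untouched.

Step 6
Reactants: 10 benzylated aldol imide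
Product: 11 (2S,3S)-3-(benzyloxy)-2-[3-(benzyloxy)propyl]-6-[(tert-butyldimethylsilyl)oxy]hexan-1-ol
Conditions: LiBH4, H2O (1 equiv), Et2O, 0 °C
Reagents that add atoms: none
Why: Chemoselective hydride reduction of the exocyclic imide carbonyl releases the primary alcohol and the recoverable auxiliary.

Step 7
Reactants: 11 primary alcohol
Product: 12 (2R,3S)-3-(benzyloxy)-2-[3-(benzyloxy)propyl]-6-[(tert-butyldimethylsilyl)oxy]hexanal
Conditions: Dess–Martin periodinane, pyridine, CH2Cl2, 0 °C → rt
Reagents that add atoms: none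
Why: Dess–Martin oxidation under buffered conditions should give the α-branched aldehyde without epimerisation.

Step 8
Reactants: 12 aldehyde
Product: 13 tert-butyl{[(4S,5S)-4-(benzyloxy)-5-[3-(benzyloxy)propyl]hept-6-yn-1-yl]oxy}dimethylsilane
Conditions: dimethyl (1-diazo-2-oxopropyl)phosphonate, K2CO3, MeOH, 0 °C → rt
Reagents that add atoms: dimethyl (1-diazo-2-oxopropyl)phosphonate, CC(=O)C(=[N+]=[N-])P(=O)(OC)OC
Why: Seyferth–Gilbert homologation in the Ohira–Bestmann form converts the aldehyde into the terminal alkyne under mild conditions that should not epimerise the α-centre.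

Step 9
Reactants: 13 terminal alkyne; 14 (E)-1-bromoprop-1-ene
Product: 16 tert-butyl{[(4S,5S,6E,8E)-4-(benzyloxy)-5-[3-(benzyloxy)propyl]-6-methyldeca-6,8-dien-1-yl]oxy}dimethylsilane, via (E)-alkenyldimethylalane 15 (not isolated)
Conditions: Me3Al, Cp2ZrCl2 (0.25 equiv), CH2Cl2, 0 °C → rt; volatiles removed; then 14, ZnCl2, Pd(PPh3)4 (5 mol %), THF, rt
Reagents that add atoms: trimethylaluminium, C[Al](C)C
Why: Zirconium-catalysed syn-carboalumination (Negishi) places methyl on the internal and aluminium on the terminal alkyne carbon, and the palladium-catalysed Negishi coupling with retention at both alkenyl partners should give the (6E,8E)-diene with the methyl group cis to the diene chain.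

Step 10
Reactants: 16 silyl ether diene
Product: 17 (4S,5S,6E,8E)-4-(benzyloxy)-5-[3-(benzyloxy)propyl]-6-methyldeca-6,8-dien-1-ol
Conditions: Bu4NF, THF, 0 °C → rt
Reagents that add atoms: none
Why: Fluoride-mediated cleavage removes the only silyl ether.

Step 11
Reactants: 17 dienol; 18 2-(triphenyl-λ5-phosphanylidene)propanal
Product: 20 (2E,6S,7S,8E,10E)-6-(benzyloxy)-7-[3-(benzyloxy)propyl]-2,8-dimethyldodeca-2,8,10-trienal, via dienal 19 (not isolated)
Conditions: Dess–Martin periodinane, CH2Cl2, rt; then 18, 40 °C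
Reagents that add atoms: none
Why: One-pot Dess–Martin oxidation and Wittig olefination with the stabilised formyl ylide should give the (E)-2-methyl enal.

Step 12
Reactants: 20 trienal
Product: 21 6α-(benzyloxy)-5β-[3-(benzyloxy)propyl]-1β,2α,4aβ-trimethyl-1,2,4a,5,6,7,8,8aα-octahydronaphthalene-1α-carbaldehyde
Conditions: Me2AlCl (1.5 equiv), CH2Cl2, −78 → −20 °C
Reagents that add atoms: none
Why: Coordination of Me2AlCl to the formyl oxygen lowers the LUMO of the enal, and a concerted but asynchronous intramolecular [4+2] cycloaddition joins chain carbons C3 to C8 and C2 to C11 (C8a–C4a and C1–C2 of the product). The closest known reaction type is the Lewis acid-promoted intramolecular Diels–Alder reaction of (E)-2-methyl-2,8,10-trienals to trans-fused octahydronaphthalenes with a quaternary formyl-bearing carbon. Ring B is closed as the cycloaddition ring (four diene and two dienophile carbons, finished by the C1–C2 bond), and ring A is closed as the fused six-membered tether ring by the C4a–C8a bond. C1 and C8a take their relative configuration from the E geometry of the enal, C2 and C4a from the E,E geometry of the diene (C2 methyl outside, C4a methyl inside), and the trans ring fusion with the C2 methyl cis to the formyl group from the endo position of the complexed formyl group. Facial selectivity towards the existing centres is needed and should be secured by the chair-like tether, in which the syn-related C5 chain and C6 benzyloxy group are both equatorial, whereas the other diene face would need both axial with a syn-axial contact between OBn and the C4a methyl. Endo over exo selectivity is needed as well and is supported by Lewis acid complexation of a terminally activated (E)-dienophile on a four-atom tether.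

Step 13
Reactants: 3 1-bromo-2,5-dimethoxy-3-methylbenzene; 21 bicyclic aldehyde
Product: 23 (2,5-dimethoxy-3-methylphenyl)[6α-(benzyloxy)-5β-[3-(benzyloxy)propyl]-1β,2α,4aβ-trimethyl-1,2,4a,5,6,7,8,8aα-octahydronaphthalen-1α-yl]methanol (both carbinol epimers), via aryllithium 22 (not isolated)
Conditions: 3, n-BuLi, THF, −78 °C; then 21, −78 → 0 °C
Reagents that add atoms: none
Why: Bromine–lithium exchange gives the aryllithium, which should add to the non-enolisable neopentyl aldehyde; the new carbinol centre forms as an epimeric mixture and is removed in step 14.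

Step 14
Reactants: 23 benzylic alcohol
Product: 24 3-[1α-(2,5-dimethoxy-3-methylbenzyl)-6α-hydroxy-1β,2α,4aβ-trimethyl-1,2,4a,5,6,7,8,8aα-octahydronaphthalen-5β-yl]propan-1-ol
Conditions: Li, NH3(l)/THF, −78 → −40 °C; then NH4Cl
Reagents that add atoms: none
Why: Dissolving-metal (Birch-type) reduction should cleave the benzylic C–O bond of the aryl carbinol and both benzyl ethers by electron transfer to the arenes, leaving the isolated C3=C4 alkene and all stereocentres untouched.

Step 15
Reactants: 24 unsaturated diol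
Product: 25 3-[1α-(2,5-dimethoxy-3-methylbenzyl)-6α-hydroxy-1β,2α,4aβ-trimethyl-8aαH-decahydronaphthalen-5β-yl]propan-1-ol
Conditions: H2 (1 atm), Pd on carbon, EtOAc, rt
Reagents that add atoms: none
Why: Heterogeneous hydrogenation saturates the cis-disubstituted ring alkene and creates no stereocentre.

Step 16
Reactants: 25 saturated diol
Product: 26 3-[1α-(2,5-dimethoxy-3-methylbenzyl)-1β,2α,4aβ-trimethyl-6-oxo-8aαH-decahydronaphthalen-5β-yl]propanoic acid
Conditions: CrO3, H2SO4, H2O, acetone, 0 °C
Reagents that add atoms: water, O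
Why: Jones oxidation converts the secondary alcohol into the C6 ketone and the primary alcohol, through the aldehyde hydrate, into the acid; fast oxidation of the secondary carbinol should prevent lactol formation.

Step 17
Reactants: 26 keto acid; 27 isopropyltriphenylphosphonium iodide
Product: 29 3-[1α-(2,5-dimethoxy-3-methylbenzyl)-1β,2α,4aβ-trimethyl-6-(propan-2-ylidene)-8aαH-decahydronaphthalen-5β-yl]propanoic acid, via isopropylidenetriphenylphosphorane 28 (not isolated)
Conditions: 27, n-BuLi, THF, 0 °C; then 26, 0 °C → reflux; aqueous HCl work-up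
Reagents that add atoms: none
Why: Wittig olefination with the non-stabilised isopropylidene ylide (the carboxylate is inert) should install the tetrasubstituted exocyclic alkene directly at C6.

Step 18
Reactants: 29 isopropylidene acid
Product: 31 CNP0286368.1: 3-[1α-(2,5-dihydroxy-3-methylbenzyl)-1β,2α,4aβ-trimethyl-6-(propan-2-ylidene)-8aαH-decahydronaphthalen-5β-yl]propanoic acid, via quinone 30 (not isolated)
Conditions: (NH4)2Ce(NO3)6, MeCN/H2O, 0 °C; then Na2S2O4, EtOAc/H2O, rt
Reagents that add atoms: water, O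
Why: Oxidative demethylation of the hydroquinone dimethyl ether by tetravalent cerium (the arene is oxidised more easily than the tetrasubstituted alkene) gives the quinone, which dithionite reduces to the hydroquinone.

**Compound list**

1 | 4-methoxy-2-methylphenol | COc1ccc(O)c(C)c1 | starting material
2 | 2-bromo-4-methoxy-6-methylphenol | COc1cc(C)c(O)c(Br)c1 | intermediate
3 | 1-bromo-2,5-dimethoxy-3-methylbenzene | COc1cc(C)c(OC)c(Br)c1 | intermediate
4 | 5-(benzyloxy)pentanoic acid | OC(=O)CCCCOCc1ccccc1 | starting material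
5 | (R)-4-benzyl-1,3-oxazolidin-2-one | O=C1N[C@H](Cc2ccccc2)CO1 | starting material
6 | (R)-4-benzyl-3-[5-(benzyloxy)pentanoyl]-1,3-oxazolidin-2-one | O=C(CCCCOCc1ccccc1)N1[C@H](Cc2ccccc2)COC1=O | intermediate
7 | 4-[(tert-butyldimethylsilyl)oxy]butanal | O=CCCCO[Si](C)(C)C(C)(C)C | starting material
8 | dibutylboron (Z)-enolate of 6 | CCCCB(CCCC)O/C(=C\CCCOCc1ccccc1)N1[C@H](Cc2ccccc2)COC1=O | intermediate
9 | (R)-4-benzyl-3-[(2R,3S)-2-[3-(benzyloxy)propyl]-6-[(tert-butyldimethylsilyl)oxy]-3-hydroxyhexanoyl]-1,3-oxazolidin-2-one | O=C([C@H](CCCOCc1ccccc1)[C@@H](O)CCCO[Si](C)(C)C(C)(C)C)N1[C@H](Cc2ccccc2)COC1=O | intermediate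
10 | (R)-4-benzyl-3-[(2R,3S)-3-(benzyloxy)-2-[3-(benzyloxy)propyl]-6-[(tert-butyldimethylsilyl)oxy]hexanoyl]-1,3-oxazolidin-2-one | O=C([C@H](CCCOCc1ccccc1)[C@@H](OCc1ccccc1)CCCO[Si](C)(C)C(C)(C)C)N1[C@H](Cc2ccccc2)COC1=O | intermediate
11 | (2S,3S)-3-(benzyloxy)-2-[3-(benzyloxy)propyl]-6-[(tert-butyldimethylsilyl)oxy]hexan-1-ol | OC[C@H](CCCOCc1ccccc1)[C@@H](OCc1ccccc1)CCCO[Si](C)(C)C(C)(C)C | intermediate
12 | (2R,3S)-3-(benzyloxy)-2-[3-(benzyloxy)propyl]-6-[(tert-butyldimethylsilyl)oxy]hexanal | O=C[C@H](CCCOCc1ccccc1)[C@@H](OCc1ccccc1)CCCO[Si](C)(C)C(C)(C)C | intermediate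
13 | tert-butyl{[(4S,5S)-4-(benzyloxy)-5-[3-(benzyloxy)propyl]hept-6-yn-1-yl]oxy}dimethylsilane | C#C[C@H](CCCOCc1ccccc1)[C@@H](OCc1ccccc1)CCCO[Si](C)(C)C(C)(C)C | intermediate
14 | (E)-1-bromoprop-1-ene | C/C=C/Br | starting material
15 | dimethyl[(1E,3S,4S)-4-(benzyloxy)-3-[3-(benzyloxy)propyl]-7-[(tert-butyldimethylsilyl)oxy]-2-methylhept-1-en-1-yl]alumane | C[Al](C)/C=C(\C)[C@H](CCCOCc1ccccc1)[C@@H](OCc1ccccc1)CCCO[Si](C)(C)C(C)(C)C | intermediate
16 | tert-butyl{[(4S,5S,6E,8E)-4-(benzyloxy)-5-[3-(benzyloxy)propyl]-6-methyldeca-6,8-dien-1-yl]oxy}dimethylsilane | C/C=C/C=C(\C)[C@H](CCCOCc1ccccc1)[C@@H](OCc1ccccc1)CCCO[Si](C)(C)C(C)(C)C | intermediate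
17 | (4S,5S,6E,8E)-4-(benzyloxy)-5-[3-(benzyloxy)propyl]-6-methyldeca-6,8-dien-1-ol | C/C=C/C=C(\C)[C@H](CCCOCc1ccccc1)[C@@H](OCc1ccccc1)CCCO | intermediate
18 | 2-(triphenyl-λ5-phosphanylidene)propanal | CC(C=O)=P(c1ccccc1)(c1ccccc1)c1ccccc1 | starting material
19 | (4S,5S,6E,8E)-4-(benzyloxy)-5-[3-(benzyloxy)propyl]-6-methyldeca-6,8-dienal | C/C=C/C=C(\C)[C@H](CCCOCc1ccccc1)[C@@H](OCc1ccccc1)CCC=O | intermediate
20 | (2E,6S,7S,8E,10E)-6-(benzyloxy)-7-[3-(benzyloxy)propyl]-2,8-dimethyldodeca-2,8,10-trienal | C/C=C/C=C(\C)[C@H](CCCOCc1ccccc1)[C@@H](OCc1ccccc1)CC/C=C(\C)C=O | intermediate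
21 | 6α-(benzyloxy)-5β-[3-(benzyloxy)propyl]-1β,2α,4aβ-trimethyl-1,2,4a,5,6,7,8,8aα-octahydronaphthalene-1α-carbaldehyde | C(O[C@H]1CC[C@H]2[C@@](C)(C=C[C@H](C)[C@]2(C)C=O)[C@@H]1CCCOCc1ccccc1)c1ccccc1 | intermediate
22 | (2,5-dimethoxy-3-methylphenyl)lithium | [Li]c1cc(OC)cc(C)c1OC | intermediate
23 | (2,5-dimethoxy-3-methylphenyl)[6α-(benzyloxy)-5β-[3-(benzyloxy)propyl]-1β,2α,4aβ-trimethyl-1,2,4a,5,6,7,8,8aα-octahydronaphthalen-1α-yl]methanol (both carbinol epimers) | C(O[C@H]1CC[C@H]2[C@@](C)(C=C[C@H](C)[C@]2(C)C(O)c2cc(OC)cc(C)c2OC)[C@@H]1CCCOCc1ccccc1)c1ccccc1 | intermediate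
24 | 3-[1α-(2,5-dimethoxy-3-methylbenzyl)-6α-hydroxy-1β,2α,4aβ-trimethyl-1,2,4a,5,6,7,8,8aα-octahydronaphthalen-5β-yl]propan-1-ol | O[C@H]1CC[C@H]2[C@@](C)(C=C[C@H](C)[C@]2(C)Cc2cc(OC)cc(C)c2OC)[C@@H]1CCCO | intermediate
25 | 3-[1α-(2,5-dimethoxy-3-methylbenzyl)-6α-hydroxy-1β,2α,4aβ-trimethyl-8aαH-decahydronaphthalen-5β-yl]propan-1-ol | O[C@H]1CC[C@H]2[C@@](C)(CC[C@H](C)[C@]2(C)Cc2cc(OC)cc(C)c2OC)[C@@H]1CCCO | intermediate
26 | 3-[1α-(2,5-dimethoxy-3-methylbenzyl)-1β,2α,4aβ-trimethyl-6-oxo-8aαH-decahydronaphthalen-5β-yl]propanoic acid | O=C1CC[C@H]2[C@@](C)(CC[C@H](C)[C@]2(C)Cc2cc(OC)cc(C)c2OC)[C@@H]1CCC(=O)O | intermediate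
27 | isopropyltriphenylphosphonium iodide | CC(C)[P+](c1ccccc1)(c1ccccc1)c1ccccc1.[I-] | starting material
28 | isopropylidenetriphenylphosphorane | CC(C)=P(c1ccccc1)(c1ccccc1)c1ccccc1 | intermediate
29 | 3-[1α-(2,5-dimethoxy-3-methylbenzyl)-1β,2α,4aβ-trimethyl-6-(propan-2-ylidene)-8aαH-decahydronaphthalen-5β-yl]propanoic acid | CC(C)=C1CC[C@H]2[C@@](C)(CC[C@H](C)[C@]2(C)Cc2cc(OC)cc(C)c2OC)[C@@H]1CCC(=O)O | intermediate
30 | 3-[1β,2α,4aβ-trimethyl-1α-[(5-methyl-3,6-dioxocyclohexa-1,4-dien-1-yl)methyl]-6-(propan-2-ylidene)-8aαH-decahydronaphthalen-5β-yl]propanoic acid | CC(C)=C1CC[C@H]2[C@@](C)(CC[C@H](C)[C@]2(C)CC2=CC(=O)C=C(C)C2=O)[C@@H]1CCC(=O)O | intermediate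
31 | CNP0286368.1: 3-[1α-(2,5-dihydroxy-3-methylbenzyl)-1β,2α,4aβ-trimethyl-6-(propan-2-ylidene)-8aαH-decahydronaphthalen-5β-yl]propanoic acid | CC(C)=C1CC[C@H]2[C@@](C)(CC[C@H](C)[C@]2(C)Cc2cc(O)cc(C)c2O)[C@@H]1CCC(=O)O | target

**Step count and risks**

Total step count: 18. Longest linear sequence: 16 steps (steps 3 to 18).

Steps most likely to fail:

1. Step 12 (key step). The cis-methyl group on the diene terminus disfavours the s-cis conformer, so the cycloaddition may be slow, and a 1,5-hydrogen shift, cationic oligomerisation or loss of endo selectivity may compete. Fallback: from 20, acetalisation with 1,2-bis(trimethylsilyloxy)ethane and TMSOTf (cat.) in CH2Cl2 at −78 °C would give the ethylene acetal of the trienal F1. On warming to −40 °C with TMSOTf the acetal should ionise to a 2-alkenyl-1,3-dioxolan-2-ylium ion, a much stronger dienophile than the aluminium-complexed enal, and this ionic Diels–Alder reaction should give the cycloadduct acetal F2 with the same relative configuration. Hydrolysis with aqueous AcOH in THF comes back to the route at 21.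

2. Step 17. Enolisation of the hindered C6 ketone by the basic ylide may take the place of addition, giving recovered ketone and erosion of the C5 configuration. Fallback: from 26, esterification with Me3SiCHN2 in MeOH/toluene would give the keto methyl ester F3. Kinetic deprotonation at the unhindered C7 methylene with KN(SiMe3)2 and trapping with PhNTf2 at −78 °C would give the C6=C7 enol triflate F4. Suzuki–Miyaura coupling with isopropenylboronic acid pinacol ester (Pd(PPh3)4, K3PO4, dioxane/H2O) would give the 6-isopropenyl diene F5. 1,4-Hydrogenation of the s-cis diene with (naphthalene)Cr(CO)3 and H2 would deliver hydrogen to C7 and to the terminal CH2 and give the isopropylidene methyl ester F6 without touching C5. Saponification with LiOH comes back to the route at 29.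

3. Step 14. The benzylic C–O bond may be cleaved incompletely, or the electron-rich dimethoxyarene may be over-reduced. Fallback: from 23, NaH, CS2 and then MeI in THF would give the benzylic S-methyl xanthate F7. Barton–McCombie reduction with Bu3SnH and AIBN in toluene at 90 °C would give the deoxygenated bis-benzyl ether F8. Hydrogenation over Pd(OH)2 on carbon in EtOAc/EtOH would cleave both benzyl ethers and saturate C3=C4 in one operation, coming back to the route at 25.

Further compounds

F1 | step 12 | ethylene acetal (1,3-dioxolane) of trienal 20 | C/C=C/C=C(\C)[C@H](CCCOCc1ccccc1)[C@@H](OCc1ccccc1)CC/C=C(\C)C1OCCO1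
F2 | step 12 | ethylene acetal (1,3-dioxolane) of aldehyde 21 | C(O[C@H]1CC[C@H]2[C@@](C)(C=C[C@H](C)[C@]2(C)C2OCCO2)[C@@H]1CCCOCc1ccccc1)c1ccccc1
F3 | step 17 | methyl ester of keto acid 26 | O=C1CC[C@H]2[C@@](C)(CC[C@H](C)[C@]2(C)Cc2cc(OC)cc(C)c2OC)[C@@H]1CCC(=O)OC
F4 | step 17 | C6=C7 enol triflate of F3 | FC(F)(F)S(=O)(=O)OC1=CC[C@H]2[C@@](C)(CC[C@H](C)[C@]2(C)Cc2cc(OC)cc(C)c2OC)[C@@H]1CCC(=O)OC
F5 | step 17 | 6-isopropenyl C6=C7 diene methyl ester | CC(=C)C1=CC[C@H]2[C@@](C)(CC[C@H](C)[C@]2(C)Cc2cc(OC)cc(C)c2OC)[C@@H]1CCC(=O)OC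
F6 | step 17 | methyl ester of isopropylidene acid 29 | CC(C)=C1CC[C@H]2[C@@](C)(CC[C@H](C)[C@]2(C)Cc2cc(OC)cc(C)c2OC)[C@@H]1CCC(=O)OC
F7 | step 14 | benzylic S-methyl xanthate of 23 | C(O[C@H]1CC[C@H]2[C@@](C)(C=C[C@H](C)[C@]2(C)C(OC(=S)SC)c2cc(OC)cc(C)c2OC)[C@@H]1CCCOCc1ccccc1)c1ccccc1
F8 | step 14 | 6α-(benzyloxy)-5β-[3-(benzyloxy)propyl]-1α-(2,5-dimethoxy-3-methylbenzyl)-1β,2α,4aβ-trimethyl-1,2,4a,5,6,7,8,8aα-octahydronaphthalene | C(O[C@H]1CC[C@H]2[C@@](C)(C=C[C@H](C)[C@]2(C)Cc2cc(OC)cc(C)c2OC)[C@@H]1CCCOCc1ccccc1)c1ccccc1
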